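**Retrosynthetic overview**

- Last operation: one mild acid treatment removes two aryl methoxymethyl (MOM) ethers and one primary silyl ether.
- Key disconnection: ring A (benzoic acid ring: C1 carboxyl, C2 hydroxyl, C3 prenyl, C6 aryloxy) carries O-aryl, CO2H and OH on the three adjacent carbons C6, C1 and C2. Cutting the C6–O and C1–CO2H bonds together leaves a C1≡C6 aryne with oxygen on C2, the ring B phenoxide and carbon dioxide.
- Aryne precursor (ortho-silylaryl triflate) from 4-bromoresorcinol: steric monosilylation, MOM protection, Br/Li exchange and prenylation, desilylation, carbamate-directed C-silylation between the two oxygens, carbamate-to-triflate exchange.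
- Ring B phenol from creosol: ortho-formylation, demethylation, mono-MOM protection through the dianion, reduction, O-silylation of the benzylic hydroxyl.
- No ring is formed; both benzene rings are bought and only joined.

Key step: step 13

Remark: the target has no stereocentre and no stereogenic double bond, so the demand for a single enantiomer places no requirement on the route. Ring A is numbered as the benzoic acid throughout.

**Route**

Step 1
Reactants: 1 4-bromoresorcinol
Product: 2 2-bromo-5-[(triisopropylsilyl)oxy]phenol
Conditions: TIPSCl (1.0 equiv), imidazole (2.0 equiv), CH2Cl2/DMF, 0 °C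
Reagents that add atoms: triisopropylsilyl chloride, CC(C)[Si](Cl)(C(C)C)C(C)C
Why: Imidazole-mediated O-silylation with the bulky silyl chloride should take place at the hydroxyl para to bromine, because the other hydroxyl is shielded by the neighbouring bromine atom, so the two oxygens are told apart sterically.

Step 2
Reactants: 2 2-bromo-5-[(triisopropylsilyl)oxy]phenol
Product: 3 [4-bromo-3-(methoxymethoxy)phenoxy]tri(propan-2-yl)silane
Conditions: MOMCl (1.3 equiv), i-Pr2NEt (1.5 equiv), CH2Cl2, 0 °C → rt
Reagents that add atoms: chloromethyl methyl ether, COCCl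
Why: Williamson-type O-alkylation of the remaining phenol gives the methoxymethyl ether, which later serves as ortho-director, as the group that polarises the aryne, and as the acid-labile mask of the C2 hydroxyl.

Step 3
Reactants: 3 [4-bromo-3-(methoxymethoxy)phenoxy]tri(propan-2-yl)silane; 4 prenyl bromide (1-bromo-3-methylbut-2-ene)
Product: 6 [3-(methoxymethoxy)-4-(3-methylbut-2-en-1-yl)phenoxy]tri(propan-2-yl)silane, via aryllithium 5 (not isolated)
Conditions: n-BuLi (1.05 equiv), THF, −78 °C; CuBr·SMe2 (10 mol %), then 4 (1.3 equiv), −78 → 0 °C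
Reagents that add atoms: n-butyllithium, [Li]CCCC (lithium in 5 only)
Why: Bromine–lithium exchange gives aryllithium 5, held by chelation to the neighbouring acetal oxygen, and copper-catalysed SN2 allylation at the unhindered primary carbon of prenyl bromide forms the aryl–CH2 bond, the silyl ether being para to the metal and therefore unable to migrate.

Step 4
Reactants: 6 [3-(methoxymethoxy)-4-(3-methylbut-2-en-1-yl)phenoxy]tri(propan-2-yl)silane
Product: 7 3-(methoxymethoxy)-4-(3-methylbut-2-en-1-yl)phenol
Conditions: TBAF (1.1 equiv), THF, 0 °C; aq. NH4Cl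
Reagents that add atoms: none
Why: Fluoride-induced cleavage of the aryl silyl ether (Si–F bond formation) frees the phenol without touching the acetal or the alkene.

Step 5
Reactants: 7 3-(methoxymethoxy)-4-(3-methylbut-2-en-1-yl)phenol
Product: 8 3-(methoxymethoxy)-4-(3-methylbut-2-en-1-yl)phenyl N-(propan-2-yl)carbamate
Conditions: i-PrNCO (1.5 equiv), Et3N (0.2 equiv), CH2Cl2, rt
Reagents that add atoms: isopropyl isocyanate, CC(C)N=C=O
Why: Amine-catalysed addition of the phenol to the isocyanate (carbamoylation) installs a secondary carbamate that directs metalation and can later be removed under mild base.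

Step 6
Reactants: 8 3-(methoxymethoxy)-4-(3-methylbut-2-en-1-yl)phenyl N-(propan-2-yl)carbamate
Product: 12 3-(methoxymethoxy)-4-(3-methylbut-2-en-1-yl)-2-(trimethylsilyl)phenyl N-(propan-2-yl)carbamate, via N-silyl carbamate 9 (not isolated), via 2-lithio N-silyl carbamate 10 (not isolated), via N-silyl C-silyl carbamate 11 (not isolated)
Conditions: TBSOTf (1.05 equiv), TMEDA (1.1 equiv), Et2O, 0 °C → rt; n-BuLi (2.0 equiv), TMEDA (2.0 equiv), −78 °C; TMSCl (3 equiv), −78 °C → rt; aq. NH4Cl
Reagents that add atoms: chlorotrimethylsilane, C[Si](C)(C)Cl; tert-butyldimethylsilyl triflate, CC(C)(C)[Si](C)(C)OS(=O)(=O)C(F)(F)F (silicon group in 9–11 only); n-butyllithium, [Li]CCCC (lithium in 10 only)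
Why: Directed ortho-metalation, in which transient N-silylation stops the carbamate from fragmenting to isocyanate, butyllithium removes the C2 proton lying between the carbamate and the methoxymethoxy group (cooperative complex-induced proximity), TMSCl silylates the aryllithium, and the N–Si bond is hydrolysed on work-up.

Step 7
Reactants: 12 3-(methoxymethoxy)-4-(3-methylbut-2-en-1-yl)-2-(trimethylsilyl)phenyl N-(propan-2-yl)carbamate
Product: 14 3-(methoxymethoxy)-4-(3-methylbut-2-en-1-yl)-2-(trimethylsilyl)phenyl trifluoromethanesulfonate, via silylphenol 13 (not isolated)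
Conditions: DBU (1.5 equiv), Et2NH (1.2 equiv), MeCN, 40 °C; then PhNTf2 (1.5 equiv), rt
Reagents that add atoms: N-phenylbis(trifluoromethanesulfonimide), O=S(=O)(N(c1ccccc1)S(=O)(=O)C(F)(F)F)C(F)(F)F
Why: E1cB cleavage of the deprotonated secondary carbamate releases the phenoxide while diethylamine scavenges the isocyanate, and O-sulfonylation of the phenoxide with the triflimide in the same flask gives the ortho-silylaryl triflate.

Step 8
Reactants: 15 creosol (2-methoxy-4-methylphenol)
Product: 16 2-hydroxy-3-methoxy-5-methylbenzaldehyde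
Conditions: MgCl2 (1.5 equiv), Et3N (3.75 equiv), (CH2O)n (6.8 equiv), MeCN, reflux; 1 M HCl
Reagents that add atoms: paraformaldehyde (as formaldehyde), C=O
Why: Magnesium-mediated ortho-formylation (Casnati–Skattebøl reaction), in which the magnesium phenoxide delivers formaldehyde to the only free ortho position (the para position carries the methyl group) and a second formaldehyde oxidises the benzylic alkoxide to the aldehyde.

Step 9
Reactants: 16 2-hydroxy-3-methoxy-5-methylbenzaldehyde
Product: 17 2,3-dihydroxy-5-methylbenzaldehyde
Conditions: BBr3 (2.5 equiv), CH2Cl2, −78 → 0 °C; H2O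
Reagents that add atoms: none
Why: Boron tribromide cleavage of the aryl methyl ether (Lewis acid-assisted SN2 at the methyl carbon) gives the catechol, and the salicylaldehyde unit is expected to survive.

Step 10
Reactants: 17 2,3-dihydroxy-5-methylbenzaldehyde
Product: 19 2-hydroxy-3-(methoxymethoxy)-5-methylbenzaldehyde, via disodium catecholate 18 (not isolated)
Conditions: NaH (2.1 equiv), DMF, 0 °C; MOMCl (1.0 equiv), 0 °C → rt; aq. NH4Cl
Reagents that add atoms: chloromethyl methyl ether, COCCl; sodium hydride, [Na+].[H-] (sodium in 18 only)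
Why: Regioselective O-alkylation of a catechol aldehyde dianion, in which the C2 oxide is stabilised by conjugation with and chelation to the formyl group, so that one equivalent of the chloromethyl ether should react at the more basic C3 oxide.

Step 11
Reactants: 19 2-hydroxy-3-(methoxymethoxy)-5-methylbenzaldehyde
Product: 20 2-(hydroxymethyl)-6-(methoxymethoxy)-4-methylphenol
Conditions: NaBH4 (1.0 equiv), MeOH/THF, 0 °C
Reagents that add atoms: none
Why: Sodium borohydride reduction of the aldehyde gives the benzylic alcohol, the acetal being inert to hydride.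

Step 12
Reactants: 20 2-(hydroxymethyl)-6-(methoxymethoxy)-4-methylphenol
Product: 21 2-{[(tert-butyldimethylsilyl)oxy]methyl}-6-(methoxymethoxy)-4-methylphenol
Conditions: TBSCl (1.05 equiv), imidazole (1.5 equiv), CH2Cl2, 0 °C
Reagents that add atoms: tert-butyldimethylsilyl chloride, CC(C)(C)[Si](C)(C)Cl
Why: Imidazole-mediated silylation should select the unhindered primary hydroxyl over the phenol, which is flanked on both sides and hydrogen-bonded to the neighbouring acetal oxygen.

Step 13
Reactants: 14 3-(methoxymethoxy)-4-(3-methylbut-2-en-1-yl)-2-(trimethylsilyl)phenyl trifluoromethanesulfonate; 21 2-{[(tert-butyldimethylsilyl)oxy]methyl}-6-(methoxymethoxy)-4-methylphenol; 22 carbon dioxide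
Product: 27 2-{2-[(tert-butyldimethylsilyloxy)methyl]-6-(methoxymethoxy)-4-methylphenoxy}-6-(methoxymethoxy)-5-(3-methylbut-2-en-1-yl)benzoic acid, via potassium phenoxide 23 (not isolated), via aryne 24 (not isolated), via aryl anion 25 (not isolated), via potassium carboxylate 26 (not isolated)
Conditions: 21 (1.2 equiv), KH (1.2 equiv), THF, 0 °C → rt; then CO2 (1 atm), KF (3 equiv), 18-crown-6 (3 equiv), 14 (1.0 equiv, slow addition), THF, 0 °C → rt; cold aq. KHSO4 (pH 3–4)
Reagents that add atoms: potassium hydride, [K+].[H-] (potassium in 23, 25 and 26 only)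
Why: Proposed new method: fluoride attack on silicon with loss of triflate releases aryne 24, the potassium phenoxide 23 adds through oxygen to the aryne carbon remote from the methoxymethoxy group (C6 of ring A), and the aryl anion 25 that develops at C1 beside that oxygen is captured by carbon dioxide to give carboxylate 26, so the O–C6 and C1–CO2H bonds are made in one flask. The closest known reactions are the three-component coupling of arynes with amines and carbon dioxide to give anthranilic acids and the metal-free, fluoride-mediated O-arylation of phenols by silylaryl triflates; a phenoxide has not been the nucleophile in the carboxylative version. No ring is closed and no stereocentre is formed. The step needs attack at C6 and not at C1, which the inductively withdrawing C2 oxygen secures by distorting the aryne and stabilising the adjacent anion, and it needs O-arylation, which the substituted ortho and para positions of ring B enforce. Carboxylation must outrun protonation, so the phenol is fully deprotonated with KH beforehand (hydrogen is the only by-product) and THF replaces acetonitrile, while slow addition of 14 keeps the aryne dilute so that carboxylate 26 does not add to a second aryne. Reversible aryl carbonate formation from 23 and carbon dioxide remains the open variable and would be tuned through the CO2 partial pressure.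

Step 14
Reactants: 27 2-{2-[(tert-butyldimethylsilyloxy)methyl]-6-(methoxymethoxy)-4-methylphenoxy}-6-(methoxymethoxy)-5-(3-methylbut-2-en-1-yl)benzoic acid
Product: 28 2-hydroxy-6-[2-hydroxy-6-(hydroxymethyl)-4-methylphenoxy]-3-(3-methylbut-2-en-1-yl)benzoic acid (target)
Conditions: HCl (0.5 M in MeOH), THF, 0 °C → rt
Reagents that add atoms: none
Why: Acid-catalysed acetal exchange removes both aryl methoxymethyl ethers and acid-catalysed methanolysis removes the primary silyl ether in one operation, while the doubly ortho-substituted acid resists Fischer esterification and dilute acid at room temperature should leave the prenyl alkene untouched.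

**Compound list**

1 | 4-bromoresorcinol (4-bromobenzene-1,3-diol) | Oc1ccc(Br)c(O)c1 | starting material
2 | 2-bromo-5-[(triisopropylsilyl)oxy]phenol | CC(C)[Si](Oc1ccc(Br)c(O)c1)(C(C)C)C(C)C | intermediate
3 | [4-bromo-3-(methoxymethoxy)phenoxy]tri(propan-2-yl)silane | CC(C)[Si](Oc1ccc(Br)c(OCOC)c1)(C(C)C)C(C)C | intermediate
4 | prenyl bromide (1-bromo-3-methylbut-2-ene) | CC(C)=CCBr | starting material
5 | {2-(methoxymethoxy)-4-[(triisopropylsilyl)oxy]phenyl}lithium | CC(C)[Si](Oc1ccc([Li])c(OCOC)c1)(C(C)C)C(C)C | intermediate (not isolated)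
6 | [3-(methoxymethoxy)-4-(3-methylbut-2-en-1-yl)phenoxy]tri(propan-2-yl)silane | CC(C)=CCc1ccc(O[Si](C(C)C)(C(C)C)C(C)C)cc1OCOC | intermediate
7 | 3-(methoxymethoxy)-4-(3-methylbut-2-en-1-yl)phenol | CC(C)=CCc1ccc(O)cc1OCOC | intermediate
8 | 3-(methoxymethoxy)-4-(3-methylbut-2-en-1-yl)phenyl N-(propan-2-yl)carbamate | CC(C)=CCc1ccc(OC(=O)NC(C)C)cc1OCOC | intermediate
9 | 3-(methoxymethoxy)-4-(3-methylbut-2-en-1-yl)phenyl N-(tert-butyldimethylsilyl)-N-(propan-2-yl)carbamate | CC(C)=CCc1ccc(OC(=O)N(C(C)C)[Si](C)(C)C(C)(C)C)cc1OCOC | intermediate (not isolated)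
10 | 2-lithio derivative of 9 (lithium on the carbon between the two oxygens) | CC(C)=CCc1ccc(OC(=O)N(C(C)C)[Si](C)(C)C(C)(C)C)c([Li])c1OCOC | intermediate (not isolated)
11 | 3-(methoxymethoxy)-4-(3-methylbut-2-en-1-yl)-2-(trimethylsilyl)phenyl N-(tert-butyldimethylsilyl)-N-(propan-2-yl)carbamate | CC(C)=CCc1ccc(OC(=O)N(C(C)C)[Si](C)(C)C(C)(C)C)c([Si](C)(C)C)c1OCOC | intermediate (not isolated)
12 | 3-(methoxymethoxy)-4-(3-methylbut-2-en-1-yl)-2-(trimethylsilyl)phenyl N-(propan-2-yl)carbamate | CC(C)=CCc1ccc(OC(=O)NC(C)C)c([Si](C)(C)C)c1OCOC | intermediate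
13 | 3-(methoxymethoxy)-4-(3-methylbut-2-en-1-yl)-2-(trimethylsilyl)phenol | CC(C)=CCc1ccc(O)c([Si](C)(C)C)c1OCOC | intermediate (not isolated)
14 | 3-(methoxymethoxy)-4-(3-methylbut-2-en-1-yl)-2-(trimethylsilyl)phenyl trifluoromethanesulfonate | CC(C)=CCc1ccc(OS(=O)(=O)C(F)(F)F)c([Si](C)(C)C)c1OCOC | intermediate
15 | creosol (2-methoxy-4-methylphenol) | COc1cc(C)ccc1O | starting material
16 | 2-hydroxy-3-methoxy-5-methylbenzaldehyde | COc1cc(C)cc(C=O)c1O | intermediate
17 | 2,3-dihydroxy-5-methylbenzaldehyde | Cc1cc(O)c(O)c(C=O)c1 | intermediate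
18 | disodium 3-formyl-5-methylbenzene-1,2-diolate | Cc1cc([O-])c([O-])c(C=O)c1.[Na+].[Na+] | intermediate (not isolated)
19 | 2-hydroxy-3-(methoxymethoxy)-5-methylbenzaldehyde | COCOc1cc(C)cc(C=O)c1O | intermediate
20 | 2-(hydroxymethyl)-6-(methoxymethoxy)-4-methylphenol | COCOc1cc(C)cc(CO)c1O | intermediate
21 | 2-{[(tert-butyldimethylsilyl)oxy]methyl}-6-(methoxymethoxy)-4-methylphenol | Cc1cc(OCOC)c(O)c(CO[Si](C)(C)C(C)(C)C)c1 | intermediate
22 | carbon dioxide | O=C=O | starting material
23 | potassium 2-{[(tert-butyldimethylsilyl)oxy]methyl}-6-(methoxymethoxy)-4-methylphenolate | Cc1cc(OCOC)c([O-])c(CO[Si](C)(C)C(C)(C)C)c1.[K+] | intermediate (not isolated)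
24 | 3-(methoxymethoxy)-4-(3-methylbut-2-en-1-yl)-1,2-didehydrobenzene (aryne) | COCOC1=C(CC=C(C)C)C=CC#C1 | intermediate (not isolated)
25 | potassium 2-aryloxy-6-(methoxymethoxy)-5-(3-methylbut-2-en-1-yl)phenyl anion (aryloxy = ring B of 21) | CC(C)=CCc1ccc(Oc2c(OCOC)cc(C)cc2CO[Si](C)(C)C(C)(C)C)[c-]c1OCOC.[K+] | intermediate (not isolated)
26 | potassium salt of acid 27 | CC(C)=CCc1ccc(Oc2c(OCOC)cc(C)cc2CO[Si](C)(C)C(C)(C)C)c(C(=O)[O-])c1OCOC.[K+] | intermediate (not isolated)
27 | 2-{2-[(tert-butyldimethylsilyloxy)methyl]-6-(methoxymethoxy)-4-methylphenoxy}-6-(methoxymethoxy)-5-(3-methylbut-2-en-1-yl)benzoic acid | CC(C)=CCc1ccc(Oc2c(OCOC)cc(C)cc2CO[Si](C)(C)C(C)(C)C)c(C(=O)O)c1OCOC | intermediate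
28 | 2-hydroxy-6-[2-hydroxy-6-(hydroxymethyl)-4-methylphenoxy]-3-(3-methylbut-2-en-1-yl)benzoic acid | CC(C)=CCc1ccc(Oc2c(O)cc(C)cc2CO)c(C(=O)O)c1O | target

**Step count and risks**

Total steps: 14 (steps 1–7 for the aryne precursor, steps 8–12 for the ring B phenol, steps 13 and 14 in common).
Longest linear sequence: 9 steps (steps 1–7, 13, 14).

Steps most likely to fail:

1. Step 13. The aryl anion may be protonated before it meets carbon dioxide. The phenoxide may be held as its carbonate, which would slow O-arylation or divert it to carbonate addition and acyl transfer. Fluoride may also erode the primary silyl ether. The fallback uses known chemistry and sets out from 14 and 21. Fluoride-mediated O-arylation of the free phenol 21 by 14 (CsF, MeCN, rt, no carbon dioxide) has the same aryne regiochemistry and should give, after protonation at C1, the diaryl ether tert-butyl{[3-(methoxymethoxy)-2-[3-(methoxymethoxy)-4-(3-methylbut-2-en-1-yl)phenoxy]-5-methylphenyl]methoxy}dimethylsilane F1. Directed ortho-metalation of F1 at the ring A carbon flanked by the aryloxy and methoxymethoxy groups (n-BuLi, TMEDA, THF, −78 → −40 °C) and quenching with carbon dioxide 22 should then give the acid, so the fallback comes back to the route at 27.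

2. Step 14. Protonation of the prenyl alkene may lead to cyclisation onto the freed C2 phenol (chroman formation) or to addition of methanol or HCl, and the benzylic alcohol may undergo solvolysis. The fallback sets out from 27 and avoids Brønsted acid. Silyl triflate with 2,2'-bipyridyl (TMSOTf, CH2Cl2, 0 °C, then water) should convert both aryl methoxymethyl ethers into phenols through pyridinium intermediates and leave the silyl ether in place. This gives 2-{2-[(tert-butyldimethylsilyloxy)methyl]-6-hydroxy-4-methylphenoxy}-6-hydroxy-5-(3-methylbut-2-en-1-yl)benzoic acid F2. Buffered fluoride (Et3N·3HF, MeCN, rt) then removes the silyl group, and the fallback comes back to the route at 28.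

3. Step 6. The carbamate may fragment to isocyanate and phenoxide if N-silylation is incomplete, the silyl triflate may attack the methoxymethyl acetal, and the alkyllithium may deprotonate the benzylic–allylic CH2 of the prenyl group. The fallback sets out from 7 and uses a tertiary carbamate, a lithium amide base and in situ trapping. Carbamoylation (Et2NCOCl, K2CO3, MeCN, reflux) gives 3-(methoxymethoxy)-4-(3-methylbut-2-en-1-yl)phenyl N,N-diethylcarbamate F3. Directed ortho-metalation with LiTMP in the presence of TMSCl (THF, −78 °C) silylates the position between the two oxygens as the anion forms and gives 3-(methoxymethoxy)-4-(3-methylbut-2-en-1-yl)-2-(trimethylsilyl)phenyl N,N-diethylcarbamate F4. Reductive cleavage of the carbamate (LiAlH4, THF, 0 °C → rt) then gives the silylphenol, so the fallback comes back to the route at 13, which is isolated in this case and triflated with PhNTf2 as in the second half of step 7 to give 14.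

**Further compounds**

F1 | step 13 | tert-butyl{[3-(methoxymethoxy)-2-[3-(methoxymethoxy)-4-(3-methylbut-2-en-1-yl)phenoxy]-5-methylphenyl]methoxy}dimethylsilane | CC(C)=CCc1ccc(Oc2c(OCOC)cc(C)cc2CO[Si](C)(C)C(C)(C)C)cc1OCOC
F2 | step 14 | 2-{2-[(tert-butyldimethylsilyloxy)methyl]-6-hydroxy-4-methylphenoxy}-6-hydroxy-5-(3-methylbut-2-en-1-yl)benzoic acid | CC(C)=CCc1ccc(Oc2c(O)cc(C)cc2CO[Si](C)(C)C(C)(C)C)c(C(=O)O)c1O
F3 | step 6 | 3-(methoxymethoxy)-4-(3-methylbut-2-en-1-yl)phenyl N,N-diethylcarbamate | CCN(CC)C(=O)Oc1ccc(CC=C(C)C)c(OCOC)c1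
F4 | step 6 | 3-(methoxymethoxy)-4-(3-methylbut-2-en-1-yl)-2-(trimethylsilyl)phenyl N,N-diethylcarbamate | CCN(CC)C(=O)Oc1ccc(CC=C(C)C)c(OCOC)c1[Si](C)(C)C
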